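## Retrosynthetic overview

- The dihydrofuran ring is cut last, at C3–C3a and C2–O1, into a 5-substituted resorcinol and silyl-protected resveratrol; forward, this is an anodic radical-cation [3+2] annulation (the proposed new step).
- The resorcinol partner is a trans-4,5-diaryl-2,2-dimethyl-1,3-dioxolane; both aryl–C bonds are cut back to the two carboxyl groups of D-tartaric acid acetonide (two nickel-electrocatalysed decarboxylative arylations).
- D-tartrate is the only source of chirality: each decarboxylative arylation rebuilds its carbon trans to its neighbour (giving the R,R-dioxolane), the dioxolane directs C3 in the annulation, and trans ring closure fixes C2.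
- Ring order: dioxolane (bought) → dihydrofuran ring (step 7); the dioxolane is opened in the last step.

Assumption: the acetonide of dimethyl D-tartrate, N-hydroxyphthalimide, 1-(benzyloxy)-4-iodobenzene, 1,3-bis(benzyloxy)-5-bromobenzene and resveratrol are bought.

## Route

**Step 1**
Reactants: 1 dimethyl (4S,5S)-2,2-dimethyl-1,3-dioxolane-4,5-dicarboxylate
Product: 2 (4S,5S)-5-(methoxycarbonyl)-2,2-dimethyl-1,3-dioxolane-4-carboxylic acid
Conditions: KOH (1.0 equiv), MeOH, 0 °C to rt; then 1 M HCl to pH 2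
Reagents that add atoms: potassium hydroxide [K+].[OH-]
Why: Monosaponification of a symmetric diester stops cleanly because the first carboxylate slows attack on the second ester; no stereocenter is touched and the trans diester does not epimerise under these conditions.

**Step 2**
Reactants: 2 (4S,5S)-5-(methoxycarbonyl)-2,2-dimethyl-1,3-dioxolane-4-carboxylic acid (1.5 equiv); 3 N-hydroxyphthalimide; 4 1-(benzyloxy)-4-iodobenzene (1.0 equiv)
Product: 6 methyl (4S,5R)-5-[4-(benzyloxy)phenyl]-2,2-dimethyl-1,3-dioxolane-4-carboxylate, via N-acyloxyphthalimide ester 5 (not isolated)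
Conditions: 3, DIC, NMP, rt, 2 h; then 4, NiCl2·6H2O (20 mol %), 2,2'-bipyridine (20 mol %), AgNO3 (30 mol %), Mg anode, RVC cathode, undivided cell, 12 mA, 2.5 F/mol, rt
Reagents that add atoms: none
Why: Carbodiimide esterification followed by nickel-electrocatalysed decarboxylative arylation of the redox-active ester (reductive cross-electrophile coupling); the dioxolanyl radical is captured by aryl–nickel anti to the neighbouring CO2Me group, so the new C5 (R) is set trans by the remaining tartrate center.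

**Step 3**
Reactants: 6 methyl (4S,5R)-5-[4-(benzyloxy)phenyl]-2,2-dimethyl-1,3-dioxolane-4-carboxylate
Product: 7 (4S,5R)-5-[4-(benzyloxy)phenyl]-2,2-dimethyl-1,3-dioxolane-4-carboxylic acid
Conditions: LiOH·H2O (1.5 equiv), THF/H2O (3:1), 0 °C; then 1 M HCl to pH 3
Reagents that add atoms: lithium hydroxide [Li+].[OH-]
Why: Ester saponification; the benzyl ether and ketal are base-stable, and any epimerisation at C4 is harmless because that carbon becomes a radical in step 4.

**Step 4**
Reactants: 7 (4S,5R)-5-[4-(benzyloxy)phenyl]-2,2-dimethyl-1,3-dioxolane-4-carboxylic acid (1.0 equiv); 3 N-hydroxyphthalimide; 8 1,3-bis(benzyloxy)-5-bromobenzene (1.5 equiv)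
Product: 10 (4R,5R)-4-[3,5-bis(benzyloxy)phenyl]-5-[4-(benzyloxy)phenyl]-2,2-dimethyl-1,3-dioxolane, via N-acyloxyphthalimide ester 9 (not isolated)
Conditions: 3, DIC, NMP, rt, 2 h; then 8, NiCl2·6H2O (20 mol %), 2,2'-bipyridine (20 mol %), AgNO3 (30 mol %), Mg anode, RVC cathode, undivided cell, 12 mA, 2.5 F/mol, rt
Reagents that add atoms: none
Why: Same nickel-electrocatalysed decarboxylative arylation; the C4 radical is trapped anti to the C5 aryl group, so the (4R,5R) trans dioxolane is set by the center made in step 2 (relay of the tartrate chirality), and the minor cis isomer is removed on silica.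

**Step 5**
Reactants: 10 (4R,5R)-4-[3,5-bis(benzyloxy)phenyl]-5-[4-(benzyloxy)phenyl]-2,2-dimethyl-1,3-dioxolane
Product: 11 5-[(4R,5R)-5-(4-hydroxyphenyl)-2,2-dimethyl-1,3-dioxolan-4-yl]benzene-1,3-diol
Conditions: H2 (1 atm), 10% Pd/C, EtOAc/EtOH (4:1), rt, stopped at full O-debenzylation
Reagents that add atoms: none
Why: Hydrogenolysis of aryl benzyl ethers is much faster than cleavage of the hindered secondary benzylic C–O bonds of the trans-diaryl dioxolane, so the ketal and both stereocenters survive.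

**Step 6**
Reactants: 12 resveratrol, (E)-5-[2-(4-hydroxyphenyl)ethenyl]benzene-1,3-diol
Product: 13 (E)-1-[3,5-bis(triisopropylsilyloxy)phenyl]-2-[4-(triisopropylsilyloxy)phenyl]ethene
Conditions: triisopropylsilyl chloride (3.6 equiv), imidazole (7 equiv), DMF, rt to 40 °C
Reagents that add atoms: triisopropylsilyl chloride CC(C)[Si](Cl)(C(C)C)C(C)C
Why: Standard phenol silylation; the bulky silyl ethers keep the stilbene electron-rich, prevent its own resorcinol ring from acting as the nucleophile, and tolerate anodic conditions.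

**Step 7**
Reactants: 11 5-[(4R,5R)-5-(4-hydroxyphenyl)-2,2-dimethyl-1,3-dioxolan-4-yl]benzene-1,3-diol (1.0 equiv); 13 (E)-1-[3,5-bis(triisopropylsilyloxy)phenyl]-2-[4-(triisopropylsilyloxy)phenyl]ethene (1.2 equiv)
Product: 14 (2S,3S)-3-[3,5-bis(triisopropylsilyloxy)phenyl]-4-[(4R,5R)-5-(4-hydroxyphenyl)-2,2-dimethyl-1,3-dioxolan-4-yl]-2-[4-(triisopropylsilyloxy)phenyl]-2,3-dihydro-1-benzofuran-6-ol
Conditions: undivided cell, graphite anode, Pt cathode, constant current (2 mA/cm2), 2.2 F/mol; Bu4NPF6 (0.1 M), 2,6-lutidine (20 mol %), HFIP/CH2Cl2 (3:1), 0 °C; 13 added over 3 h; run to about 80% conversion of 11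
Reagents that add atoms: none
Why: Proposed new method: the anode takes one electron from stilbene 13, the most easily oxidised component (estimated about 0.3 V below the un-ionised resorcinol in HFIP); the radical cation is attacked at C8 (the carbon remote from the 4-silyloxyphenyl ring) by the resorcinol carbon that is para to one hydroxyl and ortho to the other; rearomatisation and a second anodic electron give the 4-silyloxybenzylic cation, which the ortho hydroxyl closes anti to the C3 aryl group (2,3-trans, so 2S follows from C3); C3 is set in the C–C bond-forming step by the tartrate-derived dioxolane, whose C4–H lies in the arene plane next to the reacting carbon (1,3-allylic strain), so that C5 with its aryl group shields one face and the stilbene, with its 3,5-disilyloxyphenyl ring stacked over the resorcinol ring, bonds from the ring-oxygen face to give 3S (the minor 2R,3R isomer is a diastereomer and is removed on silica); the closest known reaction types are the anodic and photocatalytic oxidative [3+2] annulations of para-alkoxyphenols with alkenes (where the phenol is oxidised), alkene radical-cation cycloadditions, and the oxidative dimerisation of resveratrol to ε-viniferin, none of which has been shown as a cross-annulation of a stilbene radical cation with a non-conjugated resorcinol or under 1,4-induction from a benzylic stereocenter.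

**Step 8**
Reactants: 14 (2S,3S)-3-[3,5-bis(triisopropylsilyloxy)phenyl]-4-[(4R,5R)-5-(4-hydroxyphenyl)-2,2-dimethyl-1,3-dioxolan-4-yl]-2-[4-(triisopropylsilyloxy)phenyl]-2,3-dihydro-1-benzofuran-6-ol
Product: 16 (1R,2R)-1-[(2S,3S)-3-(3,5-dihydroxyphenyl)-6-hydroxy-2-(4-hydroxyphenyl)-2,3-dihydro-1-benzofuran-4-yl]-2-(4-hydroxyphenyl)ethane-1,2-diol, via acetonide pentaphenol 15 (not isolated)
Conditions: Bu4NF (3.5 equiv), AcOH (4 equiv), THF, 0 °C, 1 h; then AcOH/H2O (4:1), 45 °C, 4 h
Reagents that add atoms: none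
Why: Buffered fluoride desilylation of the three aryl silyl ethers, then acid-catalysed ketal hydrolysis, which cleaves at the ketal carbon and leaves both carbinol centers untouched; no stereocenter is formed, and the 2,3-trans ring is the thermodynamic arrangement.

## Compound list

1 | dimethyl (4S,5S)-2,2-dimethyl-1,3-dioxolane-4,5-dicarboxylate | COC(=O)[C@H]1OC(C)(C)O[C@@H]1C(=O)OC | starting material
2 | (4S,5S)-5-(methoxycarbonyl)-2,2-dimethyl-1,3-dioxolane-4-carboxylic acid | COC(=O)[C@H]1OC(C)(C)O[C@@H]1C(O)=O | intermediate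
3 | N-hydroxyphthalimide | O=C1N(O)C(=O)c2ccccc12 | starting material
4 | 1-(benzyloxy)-4-iodobenzene | Ic1ccc(OCc2ccccc2)cc1 | starting material
5 | 1,3-dioxoisoindolin-2-yl methyl (4S,5S)-2,2-dimethyl-1,3-dioxolane-4,5-dicarboxylate | COC(=O)[C@H]1OC(C)(C)O[C@@H]1C(=O)ON2C(=O)c3ccccc3C2=O | intermediate (not isolated)
6 | methyl (4S,5R)-5-[4-(benzyloxy)phenyl]-2,2-dimethyl-1,3-dioxolane-4-carboxylate | COC(=O)[C@H]1OC(C)(C)O[C@@H]1c2ccc(OCc3ccccc3)cc2 | intermediate
7 | (4S,5R)-5-[4-(benzyloxy)phenyl]-2,2-dimethyl-1,3-dioxolane-4-carboxylic acid | OC(=O)[C@H]1OC(C)(C)O[C@@H]1c2ccc(OCc3ccccc3)cc2 | intermediate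
8 | 1,3-bis(benzyloxy)-5-bromobenzene | Brc1cc(OCc2ccccc2)cc(OCc2ccccc2)c1 | starting material
9 | 1,3-dioxoisoindolin-2-yl (4S,5R)-5-[4-(benzyloxy)phenyl]-2,2-dimethyl-1,3-dioxolane-4-carboxylate | O=C(ON1C(=O)c2ccccc2C1=O)[C@H]3OC(C)(C)O[C@@H]3c4ccc(OCc5ccccc5)cc4 | intermediate (not isolated)
10 | (4R,5R)-4-[3,5-bis(benzyloxy)phenyl]-5-[4-(benzyloxy)phenyl]-2,2-dimethyl-1,3-dioxolane | c1c(OCc2ccccc2)cc(OCc2ccccc2)cc1[C@H]3OC(C)(C)O[C@@H]3c4ccc(OCc5ccccc5)cc4 | intermediate
11 | 5-[(4R,5R)-5-(4-hydroxyphenyl)-2,2-dimethyl-1,3-dioxolan-4-yl]benzene-1,3-diol | Oc1cc(O)cc(c1)[C@H]2OC(C)(C)O[C@@H]2c3ccc(O)cc3 | intermediate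
12 | resveratrol, (E)-5-[2-(4-hydroxyphenyl)ethenyl]benzene-1,3-diol | Oc1ccc(/C=C/c2cc(O)cc(O)c2)cc1 | starting material
13 | (E)-1-[3,5-bis(triisopropylsilyloxy)phenyl]-2-[4-(triisopropylsilyloxy)phenyl]ethene | CC(C)[Si](C(C)C)(C(C)C)Oc1ccc(/C=C/c2cc(O[Si](C(C)C)(C(C)C)C(C)C)cc(O[Si](C(C)C)(C(C)C)C(C)C)c2)cc1 | intermediate
14 | (2S,3S)-3-[3,5-bis(triisopropylsilyloxy)phenyl]-4-[(4R,5R)-5-(4-hydroxyphenyl)-2,2-dimethyl-1,3-dioxolan-4-yl]-2-[4-(triisopropylsilyloxy)phenyl]-2,3-dihydro-1-benzofuran-6-ol | Oc1ccc(cc1)[C@H]2OC(C)(C)O[C@@H]2c3cc(O)cc4c3[C@H](c5cc(O[Si](C(C)C)(C(C)C)C(C)C)cc(O[Si](C(C)C)(C(C)C)C(C)C)c5)[C@@H](c6ccc(O[Si](C(C)C)(C(C)C)C(C)C)cc6)O4 | intermediate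
15 | 5-[(2S,3S)-6-hydroxy-4-[(4R,5R)-5-(4-hydroxyphenyl)-2,2-dimethyl-1,3-dioxolan-4-yl]-2-(4-hydroxyphenyl)-2,3-dihydro-1-benzofuran-3-yl]benzene-1,3-diol | Oc1ccc(cc1)[C@H]2OC(C)(C)O[C@@H]2c3cc(O)cc4c3[C@H](c5cc(O)cc(O)c5)[C@@H](c6ccc(O)cc6)O4 | intermediate (not isolated)
16 | (1R,2R)-1-[(2S,3S)-3-(3,5-dihydroxyphenyl)-6-hydroxy-2-(4-hydroxyphenyl)-2,3-dihydro-1-benzofuran-4-yl]-2-(4-hydroxyphenyl)ethane-1,2-diol | Oc1ccc([C@@H](O)[C@H](O)c2cc(O)cc3c2[C@H](c2cc(O)cc(O)c2)[C@@H](c2ccc(O)cc2)O3)cc1 | target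

## Step count and risks

Total steps: 8. Longest linear sequence: 7 (steps 1, 2, 3, 4, 5, 7, 8).

**Step 7 (the new annulation) is the most likely to fail.** Three things can go wrong: the facial selectivity may be low or reversed, the resorcinol may react at the carbon between its two hydroxyls, and the stilbene may dimerise. The fallback sets out from 11 and comes back to the route at 15, using known two-electron chemistry. Condensing 11 with commercial 3,5-bis(benzyloxy)benzaldehyde and sodium 4-methylbenzenesulfinate (HCO2H, CH2Cl2/H2O, rt) gives the ortho-(α-sulfonylbenzyl)phenol, sulfone F1, as an epimer mixture at the new carbon, which does not matter. Cs2CO3 in CH2Cl2 eliminates sulfinate to the quinone methide, which undergoes the known formal [4+1] annulation with the ylide of [4-(benzyloxy)benzyl]dimethylsulfonium chloride, sulfonium salt F2 (from commercial 4-(benzyloxy)benzyl chloride and Me2S). This gives the trans-2,3-diaryl-2,3-dihydrobenzofuran, tribenzyl ether F3, whose two trans diastereomers are separated on silica. Hydrogenolysis as in step 5 (H2, Pd/C, EtOAc) gives 15, which goes through the acid stage of step 8.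

**Step 4 (second decarboxylative arylation).** The radical is now flanked by an aryl group and the aryl bromide is electron-rich, so the reductive coupling may stall or give protodecarboxylation. The fallback sets out from 7 and 8 and comes back at 10. Ester 9 is made from 7 and 3 (DIC, CH2Cl2) and isolated. Bromide 8 is converted (Mg, LiCl, THF; then ZnCl2) into [3,5-bis(benzyloxy)phenyl]zinc chloride, arylzinc F4. The two are joined by the known thermal nickel-catalysed decarboxylative Negishi arylation (NiCl2·DME 20 mol %, 4,4'-di-tert-butyl-2,2'-bipyridine 40 mol %, THF/DMF, rt), which replaces the aryl electrophile and the electrode by an aryl nucleophile and gives 10 with the same trans control.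

**Step 8 (final deprotection).** In acid, the free pentaphenol can ionise at the 4-hydroxybenzylic carbinol carbon, which would cause epimerisation or Friedel–Crafts closure onto the C3 resorcinol ring. The fallback sets out from 15 and comes back at 16. Step 8 is stopped after the fluoride stage and 15 is isolated. Ac2O, pyridine and DMAP convert it into the acetonide pentaacetate F5, whose electron-poor rings neither stabilise a benzylic cation nor act as Friedel–Crafts donors. The ketal is then cleaved with stronger acid (TFA/H2O 9:1, 0 °C) to the diol pentaacetate F6, and the acetates are removed with K2CO3 in degassed MeOH at 0 °C to give 16.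

## Further compounds

F1 | step 7 | 4-{[3,5-bis(benzyloxy)phenyl](4-methylbenzenesulfonyl)methyl}-5-[(4R,5R)-5-(4-hydroxyphenyl)-2,2-dimethyl-1,3-dioxolan-4-yl]benzene-1,3-diol (epimer mixture at the sulfonyl-bearing carbon) | Oc1cc(O)c(C(c2cc(OCc3ccccc3)cc(OCc3ccccc3)c2)S(=O)(=O)c2ccc(C)cc2)c(c1)[C@H]4OC(C)(C)O[C@@H]4c5ccc(O)cc5
F2 | step 7 | [4-(benzyloxy)benzyl]dimethylsulfonium chloride | C[S+](C)Cc1ccc(OCc2ccccc2)cc1.[Cl-]
F3 | step 7 | (2S,3S)-3-[3,5-bis(benzyloxy)phenyl]-2-[4-(benzyloxy)phenyl]-4-[(4R,5R)-5-(4-hydroxyphenyl)-2,2-dimethyl-1,3-dioxolan-4-yl]-2,3-dihydro-1-benzofuran-6-ol | Oc1ccc(cc1)[C@H]2OC(C)(C)O[C@@H]2c3cc(O)cc4c3[C@H](c5cc(OCc6ccccc6)cc(OCc6ccccc6)c5)[C@@H](c7ccc(OCc8ccccc8)cc7)O4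
F4 | step 4 | [3,5-bis(benzyloxy)phenyl]zinc chloride | Cl[Zn]c1cc(OCc2ccccc2)cc(OCc2ccccc2)c1
F5 | step 8 | pentaacetate of 15: 5-[(2S,3S)-6-acetoxy-2-(4-acetoxyphenyl)-4-[(4R,5R)-5-(4-acetoxyphenyl)-2,2-dimethyl-1,3-dioxolan-4-yl]-2,3-dihydro-1-benzofuran-3-yl]-1,3-phenylene diacetate | CC(=O)Oc1ccc(cc1)[C@H]2OC(C)(C)O[C@@H]2c3cc(OC(C)=O)cc4c3[C@H](c5cc(OC(C)=O)cc(OC(C)=O)c5)[C@@H](c6ccc(OC(C)=O)cc6)O4
F6 | step 8 | pentaacetate of 16 (all five phenols acetylated, (1R,2R)-diol free) | CC(=O)Oc1ccc(cc1)[C@@H](O)[C@H](O)c2cc(OC(C)=O)cc3c2[C@H](c4cc(OC(C)=O)cc(OC(C)=O)c4)[C@@H](c5ccc(OC(C)=O)cc5)O3
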